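Numbering: the flavanone half has rings A (benzo), C (dihydropyranone) and B (aryl, primed atoms). The flavone half has rings D (benzo), E (pyranone) and F (aryl), with double-primed atoms.
Cuts: first C2–C1' (ring B off the flavanone), then C7''–C8'' and C4a''–C5'' of ring D. The crowded C3'–C6'' biaryl bond is never made by coupling, because it is the benzylic C–C bond of 2-hydroxyphenylacetic acid.
Enabling feature: C6'' bears ring B and lies between the hydroxylated C5'' and C7'', so C5''–C6''(aryl)–C7'' is an arylmalonyl unit. C8'', C8a'' and C4a'' are the methyl carbon, C2 and C3 of a 6-aryl-2-methyl-4-pyranone that already holds ring E, ring F and O1''.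
Forward order: ring E (triketone cyclodehydration), ring D ([3+3] double C-acylation), benzylation and borylation of ring B, the ring A/C chromone from phloroacetophenone, C2–C1' union, global hydrogenolysis.
Stereochemistry: the only stereocentre, C2 (S), is set by a ligand-controlled enantioselective conjugate addition of the arylboronic acid to 7-benzyloxy-5-methoxychromone. No basic step follows it.

Key step: step 8

Assumption: the C3'–C6'' axis carries no descriptor in the target, so rotation about it is taken as fast at room temperature in the free pentaphenol, and slowly interconverting rotamers of benzylated intermediates count as one compound.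
Assumption: with cyclic enones the (S)-pyridine-oxazoline ligand places the aryl group on the face that corresponds to (2R) in a flavanone. The (R)-ligand is therefore specified, and its antipode would be used if the first experiment shows the opposite sense.

Step 1
Reactants: 1 methyl 4-hydroxybenzoate
Product: 2 methyl 4-(benzyloxy)benzoate
Conditions: BnBr (1.1 equiv), K2CO3, acetone, reflux
Reagents that add atoms: benzyl bromide, BrCc1ccccc1
Why: Williamson etherification of a phenoxide with a primary benzylic halide, under carbonate conditions that leave the methyl ester intact.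

Step 2
Reactants: 2 methyl 4-(benzyloxy)benzoate; 3 acetylacetone
Product: 4 1-[4-(benzyloxy)phenyl]hexane-1,3,5-trione
Conditions: 3 (2 equiv), LiN(i-Pr)2 (4 equiv), THF, −78 → 0 °C; 2, 0 °C → rt; 1 M HCl
Reagents that add atoms: none
Why: The terminal carbon of the acetylacetone 1,3-dianion is its most nucleophilic site, so Claisen-type acylation by the non-enolisable benzoate should give the linear triketone, with the second equivalent of dianion absorbing the acidity of the product.

Step 3
Reactants: 4 1-[4-(benzyloxy)phenyl]hexane-1,3,5-trione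
Product: 5 2-[4-(benzyloxy)phenyl]-6-methyl-4H-pyran-4-one
Conditions: p-TsOH·H2O (10 mol %), toluene, reflux, Dean–Stark trap
Reagents that add atoms: none
Why: Acid-catalysed cyclodehydration of a 1,3,5-triketone (enol oxygen at C1 onto C5, loss of water) is the standard entry to 2,6-disubstituted 4-pyranones, can give only one ring, and under catalytic sulfonic acid spares the benzyl ether.

Step 4
Reactants: 6 2-hydroxyphenylacetic acid
Product: 7 (5-bromo-2-hydroxyphenyl)acetic acid
Conditions: NBS (1.0 equiv), MeCN, 0 °C → rt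
Reagents that add atoms: N-bromosuccinimide, O=C1CCC(=O)N1Br
Why: Electrophilic aromatic bromination is directed by the phenol to its unhindered para position (C5), and the near-neutral medium avoids lactonisation to the benzofuranone.

Step 5
Reactants: 7 (5-bromo-2-hydroxyphenyl)acetic acid
Product: 9 [2-(benzyloxy)-5-bromophenyl]acetic acid, via benzyl ester 8 (not isolated)
Conditions: BnBr (2.3 equiv), K2CO3, DMF, 50 °C; then 2 M NaOH, MeOH, 50 °C; 1 M HCl
Reagents that add atoms: benzyl bromide, BrCc1ccccc1; sodium hydroxide (supplies the acid OH oxygen), [Na+].[OH-]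
Why: Exhaustive O-alkylation (Williamson etherification plus carboxylate alkylation) followed by saponification in the same flask removes only the ester benzyl group, since aryl benzyl ethers are inert to hydroxide.

Step 6
Reactants: 9 [2-(benzyloxy)-5-bromophenyl]acetic acid
Product: 10 2-[2-(benzyloxy)-5-bromophenyl]propanedioic acid
Conditions: LiN(i-Pr)2 (2.1 equiv), THF, −78 → −20 °C; CO2 (g), −78 → 0 °C; 1 M HCl, 0 °C
Reagents that add atoms: carbon dioxide, O=C=O
Why: Carboxylation of the arylacetic acid dianion (Ivanov-type enediolate) is the classical route to arylmalonic acids, the amide base does not exchange the aryl bromide at low temperature, and cold acidification prevents decarboxylation.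

Step 7
Reactants: 10 2-[2-(benzyloxy)-5-bromophenyl]propanedioic acid
Product: 12 2-[2-(benzyloxy)-5-bromophenyl]-3-oxoprop-2-enoyl chloride [(chlorocarbonyl)arylketene; used at once as a toluene solution], via malonyl dichloride 11 (not isolated)
Conditions: (COCl)2 (2.5 equiv), DMF (cat.), CH2Cl2, 0 °C → rt; evaporate; toluene, 90 °C, N2 stream
Reagents that add atoms: oxalyl chloride, O=C(Cl)C(=O)Cl
Why: Acid chloride formation followed by thermal loss of HCl from the arylmalonyl dichloride is the established preparation of (chlorocarbonyl)arylketenes, which are stabilised by conjugation with the aryl and acyl groups.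

Step 8
Reactants: 5 2-[4-(benzyloxy)phenyl]-6-methyl-4H-pyran-4-one; 12 2-[2-(benzyloxy)-5-bromophenyl]-3-oxoprop-2-enoyl chloride
Product: 14 6-[2-(benzyloxy)-5-bromophenyl]-2-[4-(benzyloxy)phenyl]-5,7-dihydroxy-4H-chromen-4-one, via silyloxy methylenepyran 13 (not isolated)
Conditions: 5, TBSOTf (1.2 equiv), 2,6-lutidine (2.5 equiv), ClCH2CH2Cl, 0 °C → rt; 12 (1.1 equiv, toluene), −30 °C → rt, then 70 °C; 1 M HCl, THF, rt
Reagents that add atoms: tert-butyldimethylsilyl triflate (its silyl group is present only in 13 and is lost again before 14), CC(C)(C)[Si](C)(C)OS(=O)(=O)C(F)(F)F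
Why: Proposed new method: O-silylation of 5 gives a 4-silyloxypyrylium triflate whose 2-methyl group is acidic enough for 2,6-lutidine, and the exocyclic dienol ether 13 so formed attacks the central carbon of ketene 12 through its methylene carbon, the one site whose reaction restores the pyrylium sextet (C7''–C8''). Proton loss regenerates an acyl-substituted methylenepyran, whose pendant acid chloride acylates pyranone C3, the nucleophilic carbon of the C3=C4 silyl enol ether, in a 6-(enolexo)-exo-trig closure (or, after loss of HCl, a 6π electrocyclisation of the dienylketene C3=C2–CH=C(OH)–C(Ar)=C=O), forming C4a''–C5''; chloride then takes the silyl group and double enolisation delivers aromatic ring D. The closest known reaction types are the [3+3] cyclocondensations of (chlorocarbonyl)phenylketene and of activated arylmalonates with 1,3-dinucleophiles, the acylation of 2-methyl-4-pyranones at the methyl carbon, and the electrocyclic benzannulation of dienylketenes, but their combination on a pyranone acting as a C,C-dinucleophile is untested. No stereocentre is formed. The step needs C-acylation rather than O-acylation twice and a single regiochemistry: the carbonyl oxygen is blocked by silicon, intramolecular O-acylation would require a four- or eight-membered ring, the two carbonyl carbons of 12 flank the aryl-bearing carbon equivalently so either order of bond formation gives the same ring, and O1'' is fixed in ring E so the 8-aryl isomer cannot arise. The irreversible gain of a benzenoid ring supplies the driving force.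

Step 9
Reactants: 14 6-[2-(benzyloxy)-5-bromophenyl]-2-[4-(benzyloxy)phenyl]-5,7-dihydroxy-4H-chromen-4-one
Product: 15 5,7-bis(benzyloxy)-6-[2-(benzyloxy)-5-bromophenyl]-2-[4-(benzyloxy)phenyl]-4H-chromen-4-one
Conditions: BnBr (3 equiv), Cs2CO3, Bu4NI (cat.), DMF, 60 °C
Reagents that add atoms: benzyl bromide, BrCc1ccccc1
Why: Williamson etherification under forcing caesium carbonate conditions also alkylates the chelated, flanked 5''-OH, which removes a 5-hydroxy-4-keto site that could otherwise bind the palladium catalysts used later.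

Step 10
Reactants: 15 5,7-bis(benzyloxy)-6-[2-(benzyloxy)-5-bromophenyl]-2-[4-(benzyloxy)phenyl]-4H-chromen-4-one
Product: 16 5,7-bis(benzyloxy)-6-[2-(benzyloxy)-5-(4,4,5,5-tetramethyl-1,3,2-dioxaborolan-2-yl)phenyl]-2-[4-(benzyloxy)phenyl]-4H-chromen-4-one
Conditions: B2pin2 (1.3 equiv), PdCl2(dppf) (5 mol %), KOAc (3 equiv), 1,4-dioxane, 90 °C
Reagents that add atoms: bis(pinacolato)diboron, CC1(C)OB(OC1(C)C)B1OC(C)(C)C(C)(C)O1
Why: Miyaura borylation (oxidative addition of the unhindered ring-B C–Br bond to zerovalent palladium, acetate-assisted transmetalation, reductive elimination) tolerates the flavone carbonyl and the benzyl ethers.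

Step 11
Reactants: 16 the pinacol boronate of step 10
Product: 17 {4-(benzyloxy)-3-[5,7-bis(benzyloxy)-2-(4-benzyloxyphenyl)-4-oxo-4H-chromen-6-yl]phenyl}boronic acid
Conditions: NaIO4 (3 equiv), NH4OAc (3 equiv), THF/acetone/H2O, rt
Reagents that add atoms: water, O
Why: Periodate cleaves the pinacol released in the hydrolysis equilibrium to acetone and so drives the boronate to the free boronic acid, the form the next transmetalation requires (oxidative deprotection of pinacol boronates).

Step 12
Reactants: 18 2,4,6-trihydroxyacetophenone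
Product: 19 1-[4-(benzyloxy)-2,6-dihydroxyphenyl]ethan-1-one
Conditions: BnBr (1.0 equiv), K2CO3 (1.0 equiv), DMF, 0 °C → rt
Reagents that add atoms: benzyl bromide, BrCc1ccccc1
Why: The 4-OH is the only phenol not hydrogen-bonded to the acetyl group and is the most acidic, so one equivalent each of base and halide should give mainly the 4-benzyl ether (regioselective Williamson etherification).

Step 13
Reactants: 19 1-[4-(benzyloxy)-2,6-dihydroxyphenyl]ethan-1-one
Product: 20 1-[4-(benzyloxy)-2-hydroxy-6-methoxyphenyl]ethan-1-one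
Conditions: MeI (1.1 equiv), K2CO3, acetone, reflux
Reagents that add atoms: iodomethane, CI
Why: The two ortho phenols are equivalent, and after the first methylation the remaining one stays chelated to the ketone and resists further alkylation under these mild Williamson conditions.

Step 14
Reactants: 20 1-[4-(benzyloxy)-2-hydroxy-6-methoxyphenyl]ethan-1-one
Product: 22 7-(benzyloxy)-5-methoxy-4H-chromen-4-one, via enaminone 21 (not isolated)
Conditions: Me2NCH(OMe)2 (2 equiv), toluene, 100 °C; evaporate; conc. HCl, CH2Cl2, 40 °C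
Reagents that add atoms: N,N-dimethylformamide dimethyl acetal, COC(OC)N(C)C
Why: Condensation of the methyl ketone with the formamide acetal gives the beta-dimethylamino enone, and acid then triggers conjugate addition of the phenol and loss of dimethylamine (enaminone route to 2,3-unsubstituted chromones).

Step 15
Reactants: 17 the arylboronic acid of step 11; 22 7-(benzyloxy)-5-methoxy-4H-chromen-4-one
Product: 23 (2S)-7-(benzyloxy)-2-{4-(benzyloxy)-3-[5,7-bis(benzyloxy)-2-(4-benzyloxyphenyl)-4-oxo-4H-chromen-6-yl]phenyl}-5-methoxy-2,3-dihydro-4H-chromen-4-one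
Conditions: 22 (2 equiv), Pd(OCOCF3)2 (10 mol %), (R)-4-tert-butyl-2-(pyridin-2-yl)-4,5-dihydrooxazole [(R)-t-BuPyOx, 12 mol %], NH4PF6 (30 mol %), H2O (5 equiv), ClCH2CH2Cl, 60 °C
Reagents that add atoms: none
Why: In this asymmetric conjugate addition of arylboronic acids to chromones, transmetalation gives a cationic aryl complex of divalent palladium, the chromone C2=C3 bond inserts in the enantiodetermining step and water protonates the palladium enolate; the tert-butyl group of the (R)-ligand should steer the aryl group to the Re face of C2 and so give (2S), while the fully substituted, ring-F-conjugated C2''=C3'' bond of ring E should not compete as an acceptor.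

Step 16
Reactants: 23 the pentabenzyl ether of step 15
Product: 24 (2S)-2-{3-[5,7-dihydroxy-2-(4-hydroxyphenyl)-4-oxo-4H-chromen-6-yl]-4-hydroxyphenyl}-7-hydroxy-5-methoxy-2,3-dihydro-4H-chromen-4-one (CNP0332590.1)
Conditions: H2 (1 atm), 10% Pd/C, THF/MeOH, rt
Reagents that add atoms: none
Why: Catalytic hydrogenolysis of the five aryl benzyl ethers under neutral conditions at one atmosphere should leave the methyl ether, both vinylogous-ester carbonyl groups, the ring-E double bond and the base-sensitive C2 stereocentre unchanged.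

Compound list
1 | methyl 4-hydroxybenzoate | COC(=O)c1ccc(O)cc1 | starting material
2 | methyl 4-(benzyloxy)benzoate | COC(=O)c1ccc(OCc2ccccc2)cc1 | intermediate
3 | acetylacetone | CC(=O)CC(C)=O | starting material
4 | 1-[4-(benzyloxy)phenyl]hexane-1,3,5-trione | CC(=O)CC(=O)CC(=O)c1ccc(OCc2ccccc2)cc1 | intermediate
5 | 2-[4-(benzyloxy)phenyl]-6-methyl-4H-pyran-4-one | Cc1cc(=O)cc(-c2ccc(OCc3ccccc3)cc2)o1 | intermediate
6 | 2-hydroxyphenylacetic acid | OC(=O)Cc1ccccc1O | starting material
7 | (5-bromo-2-hydroxyphenyl)acetic acid | OC(=O)Cc1cc(Br)ccc1O | intermediate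
8 | benzyl [2-(benzyloxy)-5-bromophenyl]acetate | O=C(Cc1cc(Br)ccc1OCc1ccccc1)OCc1ccccc1 | intermediate
9 | [2-(benzyloxy)-5-bromophenyl]acetic acid | OC(=O)Cc1cc(Br)ccc1OCc1ccccc1 | intermediate
10 | 2-[2-(benzyloxy)-5-bromophenyl]propanedioic acid | OC(=O)C(C(=O)O)c1cc(Br)ccc1OCc1ccccc1 | intermediate
11 | 2-[2-(benzyloxy)-5-bromophenyl]propanedioyl dichloride | O=C(Cl)C(C(=O)Cl)c1cc(Br)ccc1OCc1ccccc1 | intermediate
12 | 2-[2-(benzyloxy)-5-bromophenyl]-3-oxoprop-2-enoyl chloride, the (chlorocarbonyl)arylketene | O=C=C(C(=O)Cl)c1cc(Br)ccc1OCc1ccccc1 | intermediate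
13 | tert-butyl({6-[4-(benzyloxy)phenyl]-2-methylidene-2H-pyran-4-yl}oxy)dimethylsilane | C=C1C=C(O[Si](C)(C)C(C)(C)C)C=C(c2ccc(OCc3ccccc3)cc2)O1 | intermediate
14 | 6-[2-(benzyloxy)-5-bromophenyl]-2-[4-(benzyloxy)phenyl]-5,7-dihydroxy-4H-chromen-4-one | O=c1cc(-c2ccc(OCc3ccccc3)cc2)oc2cc(O)c(-c3cc(Br)ccc3OCc3ccccc3)c(O)c12 | intermediate
15 | 5,7-bis(benzyloxy)-6-[2-(benzyloxy)-5-bromophenyl]-2-[4-(benzyloxy)phenyl]-4H-chromen-4-one | O=c1cc(-c2ccc(OCc3ccccc3)cc2)oc2cc(OCc3ccccc3)c(-c3cc(Br)ccc3OCc3ccccc3)c(OCc3ccccc3)c12 | intermediate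
16 | pinacol boronate of 15 (Bpin in place of Br) | O=c1cc(-c2ccc(OCc3ccccc3)cc2)oc2cc(OCc3ccccc3)c(-c3cc(B4OC(C)(C)C(C)(C)O4)ccc3OCc3ccccc3)c(OCc3ccccc3)c12 | intermediate
17 | {4-(benzyloxy)-3-[5,7-bis(benzyloxy)-2-(4-benzyloxyphenyl)-4-oxo-4H-chromen-6-yl]phenyl}boronic acid | O=c1cc(-c2ccc(OCc3ccccc3)cc2)oc2cc(OCc3ccccc3)c(-c3cc(B(O)O)ccc3OCc3ccccc3)c(OCc3ccccc3)c12 | intermediate
18 | 2,4,6-trihydroxyacetophenone | CC(=O)c1c(O)cc(O)cc1O | starting material
19 | 1-[4-(benzyloxy)-2,6-dihydroxyphenyl]ethan-1-one | CC(=O)c1c(O)cc(OCc2ccccc2)cc1O | intermediate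
20 | 1-[4-(benzyloxy)-2-hydroxy-6-methoxyphenyl]ethan-1-one | COc1cc(OCc2ccccc2)cc(O)c1C(C)=O | intermediate
21 | (E)-1-[4-(benzyloxy)-2-hydroxy-6-methoxyphenyl]-3-(dimethylamino)prop-2-en-1-one | COc1cc(OCc2ccccc2)cc(O)c1C(=O)/C=C/N(C)C | intermediate
22 | 7-(benzyloxy)-5-methoxy-4H-chromen-4-one | COc1cc(OCc2ccccc2)cc2occc(=O)c12 | intermediate
23 | (2S)-pentabenzyl ether of the target | COc1cc(OCc2ccccc2)cc2c1C(=O)C[C@@H](c1ccc(OCc3ccccc3)c(-c3c(OCc4ccccc4)cc4oc(-c5ccc(OCc6ccccc6)cc5)cc(=O)c4c3OCc3ccccc3)c1)O2 | intermediate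
24 | CNP0332590.1, (2S)-2-{3-[5,7-dihydroxy-2-(4-hydroxyphenyl)-4-oxo-4H-chromen-6-yl]-4-hydroxyphenyl}-7-hydroxy-5-methoxy-2,3-dihydro-4H-chromen-4-one | COc1cc(O)cc2c1C(=O)C[C@@H](c1ccc(O)c(-c3c(O)cc4oc(-c5ccc(O)cc5)cc(=O)c4c3O)c1)O2 | target

Total step count: 16.
Longest linear sequence: 10 steps (steps 4, 5, 6, 7, 8, 9, 10, 11, 15 and 16, from 6 to 24).

Steps most likely to fail

Step 8.
- What may go wrong:
  - Soft enolisation of the silyloxypyrylium salt may be incomplete.
  - The amine may induce oligomerisation of the ketene.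
  - The sequence may stop after the first acylation because C3 is too weak a nucleophile.
  - The ortho benzyloxy oxygen may attack the acyl chloride, with loss of its benzyl group.
- Fallback (known chemistry, accepting the biaryl coupling): it sets out from 19 and 2 and rejoins the route at 15.
  - The polyanion of 19 (LiN(SiMe3)2, THF, −78 °C → rt) is acylated by ester 2 to give 1-[4-(benzyloxy)-2,6-dihydroxyphenyl]-3-[4-(benzyloxy)phenyl]propane-1,3-dione F1.
  - p-TsOH in refluxing toluene cyclodehydrates this to 7-(benzyloxy)-2-[4-(benzyloxy)phenyl]-5-hydroxy-4H-chromen-4-one F2.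
  - Iodination ortho to the free chelated phenol (benzyltrimethylammonium dichloroiodate, CaCO3, CH2Cl2/MeOH) gives the 6-iodo-5-hydroxyflavone F3.
  - Benzylation (BnBr, Cs2CO3, DMF) gives 5,7-bis(benzyloxy)-2-[4-(benzyloxy)phenyl]-6-iodo-4H-chromen-4-one F4.
  - Suzuki–Miyaura coupling of F4 at the C–I bond with commercial [2-(benzyloxy)-5-bromophenyl]boronic acid (Pd(PPh3)4, aq. Na2CO3, DME, 80 °C) gives 15.

Step 15.
- What may go wrong:
  - Insertion into the electron-rich 5,7-dioxygenated chromone may be slow, which leaves time for protodeboronation and homocoupling of the valuable boronic acid.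
  - Facial selectivity may erode with the bulky meta-substituted aryl group.
- Fallback: it sets out from 15 and 20 and rejoins the route at 23.
  - Reductive carbonylation of 15 (Pd(OAc)2, n-butyldi(1-adamantyl)phosphine, CO/H2, TMEDA, toluene, 100 °C) gives 4-(benzyloxy)-3-[5,7-bis(benzyloxy)-2-(4-benzyloxyphenyl)-4-oxo-4H-chromen-6-yl]benzaldehyde F5.
  - Claisen–Schmidt condensation with 20 (KOH, EtOH/THF, rt) gives the (E)-2'-hydroxychalcone F6.
  - NaOAc in refluxing EtOH closes ring C by intramolecular oxa-Michael addition to give the racemic flavanone F7.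
  - Preparative chromatography on a chiral stationary phase delivers 23. The (2R)-antipode F8 is re-equilibrated through the chalcone with NaOAc and recycled.

Step 7.
- What may go wrong:
  - The arylmalonic acid may decarboxylate during activation.
  - The ortho oxygen may lactonise onto the acyl chloride with loss of the benzyl group.
  - The ketene may dimerise on concentration.
  - Residual dichloride 11 is harmless, since 2,6-lutidine would convert it into 12 in step 8.
- Fallback: it sets out from 10 and rejoins the route at 14.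
  - N,N'-dicyclohexylcarbodiimide and 2,4,6-trichlorophenol (CH2Cl2, 0 °C) convert 10, without any acid chloride, into the storable bis(2,4,6-trichlorophenyl) 2-[2-(benzyloxy)-5-bromophenyl]propanedioate F9.
  - With i-Pr2NEt in warm toluene, F9 releases an (aryloxycarbonyl)arylketene by loss of trichlorophenoxide.
  - This ketene is offered to 13, generated as in step 8, and the second aryl ester serves as the acyl donor for closure at C3.

Further compounds
F1 | step 8 | 1-[4-(benzyloxy)-2,6-dihydroxyphenyl]-3-[4-(benzyloxy)phenyl]propane-1,3-dione | O=C(CC(=O)c1c(O)cc(OCc2ccccc2)cc1O)c1ccc(OCc2ccccc2)cc1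
F2 | step 8 | 7-(benzyloxy)-2-[4-(benzyloxy)phenyl]-5-hydroxy-4H-chromen-4-one | O=c1cc(-c2ccc(OCc3ccccc3)cc2)oc2cc(OCc3ccccc3)cc(O)c12
F3 | step 8 | 7-(benzyloxy)-2-[4-(benzyloxy)phenyl]-5-hydroxy-6-iodo-4H-chromen-4-one | O=c1cc(-c2ccc(OCc3ccccc3)cc2)oc2cc(OCc3ccccc3)c(I)c(O)c12
F4 | step 8 | 5,7-bis(benzyloxy)-2-[4-(benzyloxy)phenyl]-6-iodo-4H-chromen-4-one | O=c1cc(-c2ccc(OCc3ccccc3)cc2)oc2cc(OCc3ccccc3)c(I)c(OCc3ccccc3)c12
F5 | step 15 | 4-(benzyloxy)-3-[5,7-bis(benzyloxy)-2-(4-benzyloxyphenyl)-4-oxo-4H-chromen-6-yl]benzaldehyde | O=Cc1ccc(OCc2ccccc2)c(-c2c(OCc3ccccc3)cc3oc(-c4ccc(OCc5ccccc5)cc4)cc(=O)c3c2OCc2ccccc2)c1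
F6 | step 15 | (E)-2'-hydroxychalcone from F5 and 20 | COc1cc(OCc2ccccc2)cc(O)c1C(=O)/C=C/c1ccc(OCc2ccccc2)c(-c2c(OCc3ccccc3)cc3oc(-c4ccc(OCc5ccccc5)cc4)cc(=O)c3c2OCc2ccccc2)c1
F7 | step 15 | racemic pentabenzyl flavanone | COc1cc(OCc2ccccc2)cc2c1C(=O)CC(c1ccc(OCc3ccccc3)c(-c3c(OCc4ccccc4)cc4oc(-c5ccc(OCc6ccccc6)cc5)cc(=O)c4c3OCc3ccccc3)c1)O2
F8 | step 15 | (2R)-pentabenzyl flavanone, antipode of 23 | COc1cc(OCc2ccccc2)cc2c1C(=O)C[C@H](c1ccc(OCc3ccccc3)c(-c3c(OCc4ccccc4)cc4oc(-c5ccc(OCc6ccccc6)cc5)cc(=O)c4c3OCc3ccccc3)c1)O2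
F9 | step 7 | bis(2,4,6-trichlorophenyl) 2-[2-(benzyloxy)-5-bromophenyl]propanedioate | O=C(Oc1c(Cl)cc(Cl)cc1Cl)C(C(=O)Oc1c(Cl)cc(Cl)cc1Cl)c1cc(Br)ccc1OCc1ccccc1
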